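# Guanipiperazine A (28): ring B from a 2-pyrone by a macrocyclizing Diels–Alder reaction

## The problem

Guanipiperazine A (28) is built from three parts: a cis-(2S,5S)-2,5-dibenzylpiperazine, a diaryl ether that ties both benzylic arms into a 14-membered ring (para carbon of ring B to the ring A carbon meta to its benzylic arm), and a guanine bonded through C8 to the ring A carbon ortho to the phenol. Ring B sits in the macrocycle as a bent para-phenylene, so any ring closure carried out on a finished ring B has to pay for strain in the closing step. The two stereocentres are 1,4-related across the piperazine and cannot usefully direct one another; both are best bought as L-amino acid derivatives and kept from epimerising, and their cis relation helps because it lets both arms fold over one face of a diketopiperazine. The guanine is polar, insoluble and rich in N–H bonds and belongs at the end, and the phenol and the two secondary amines must be masked and unmasked so that the one free ortho position of ring A stays open for the guanine carbon. The fragile groups are those a cycloaddition route introduces: a 2-pyrone, which hydroxide, alkoxides and amines open, and an aryl ethynyl ether, which acids hydrate, carboxylic acids add to, and whose reliable synthesis needs an alkyllithium that no ester, carbamate or pyrone survives. The feature that makes the key step possible is ring B itself: its only substituents are the ether oxygen and the benzylic CH2, para to each other, so the oxygen-bearing carbon and one ortho carbon can come from an ethynyl ether on ring A and the other four carbons from C3–C6 of a 5-alkyl-2-pyrone, whose O1–C2 unit leaves as carbon dioxide.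

## Retrosynthesis

**28 ⇒ 27 ⇒ 24 + 25.** After removal of two carbamates, the C8–N7 and C8–N9 bonds of the purine are cut. This brings the guanine in last and convergently, from salicylaldehyde 24 and the purchasable triaminopyrimidinone 25. The neighbouring cut, a C8–aryl cross-coupling, would need a protected 8-haloguanine and a hindered ortho-metallated phenol. The forward reaction must form the imine at the 5-amino group and close the ring oxidatively without harming the carbamates.

**24 ⇒ 23 ⇒ 22 ⇒ 21 ⇒ 20.** The formyl C–C bond is cut, and functional groups are then adjusted back to the macrocyclic diketopiperazine 20. In phenol 23 the para position is blocked and one ortho position carries the aryloxy group, so ortho-formylation has a single site. 23 comes from aminophenol 22, 22 from methyl ether 21, and 21 from 20 by reduction of both lactams. The diketopiperazine is the form chosen to pass through the ring closure because two amino acids give it directly, it needs no N-protection, and it folds its side chains together. The forward steps need a lactam reduction inside a strained ring and a demethylation that spares the diaryl ether.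

**20 ⇒ 18 (through 19).** The two C–C bonds of ring B are cut that join its oxygen-bearing carbon and the adjacent CH to the rest of the ring. Against the neighbouring C–O cut (ring closure by etherification of a finished ring B), this cut removes ring B and the macrocycle together and leaves 18, a diketopiperazine with two unstrained side chains. The forward reaction is asked for an inverse-demand cycloaddition of an unactivated 5-alkyl-2-pyrone, para rather than meta bridging, and intramolecular reaction at high dilution.

**18 ⇒ 17 ⇒ 15 ⇒ 6 + 14.** The alkyne C–H is traced to a C–Si bond (17), and the two amide bonds of the diketopiperazine are cut to give acid 6 and amine 14 via dipeptide 15. The ethynyl ether cannot be made once esters, carbamates or the pyrone are present, and it does not survive acid. It is therefore carried in silyl-capped form inside 14, and every later deprotection uses base or fluoride: Fmoc on nitrogen, a methyl ester as acyl donor for lactamisation. Ring A is the amine partner so that no free carboxylic acid shares a molecule with the ynol ether. The forward steps must run amide coupling, Fmoc cleavage and lactamisation in the presence of a 2-pyrone.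

**14 ⇒ 13 ⇒ 10 + 11, and 10 ⇒ 8 ⇒ 7.** The aryl–CH2 bond is cut, to be made by Negishi coupling; the stereocentre is bought with iodoalanine 11. The neighbouring Cα–Cβ cut (enolate alkylation) needs more steps to the electrophile and an acid to release the amino ester, and a chiral-pool amino acid with the phenol in place would put ester and carbamate ahead of the alkyllithium step. Aryl chloride 10 comes from phenol 7 through dichlorovinyl ether 8 and acetylide 9. Chloride is the coupling handle because a bromide or iodide would undergo halogen–lithium exchange. The forward reaction is asked to couple an electron-rich aryl chloride.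

**6 ⇒ 5 ⇒ 2 + 3, and 2 ⇒ 1.** The pyrone C5–CH2 bond is cut by the same logic, using iodoalanine 3 and bromopyrone 2, which comes from coumalic acid 1 by bromodecarboxylation. The alternative, asymmetric alkylation with a 5-(halomethyl)pyrone, takes three more steps and exposes the pyrone to hydroxide; it is kept as a fallback. The pyrone must survive the organozinc and the acidolysis that frees 6.

## Roads not taken

**Alternative 1:** The cut is the imidazole ring of the purine. The forward key step condenses the bis-Boc macrocyclic salicylaldehyde A2 with the triaminopyrimidinone A3 and closes the imine oxidatively to bis-Boc guanipiperazine A, A1.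
- Merits: the polar heterocycle arrives last, the chemistry is precedented, and only one ortho position is available.
- Weak point: it says nothing about how the 14-membered ring of A2 is made. That would fall back on a C–O ring closure of a finished ring B, with strain and dilution penalties.
- Comparison: as an endgame it is at least as good as anything else, and the chosen plan adopts it unchanged (A1 is 27, A2 is 24, A3 is 25; steps 16 and 17). Its key step is safer than the one chosen here. What the chosen plan sets against it is an answer to the question it leaves open: ring B and the macrocycle are made in one event that is driven by aromatisation.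

**Alternative 2:** The cut is the bond between piperazine C5 and the ring A benzylic carbon. In the forward step a strong amide base acts on the 4-hydroxybenzyl sulfone A5: it unmasks quinone-methide reactivity at ring A and enolises the N-Boc lactam, and intramolecular 1,6-addition closes the ring to the macrocyclic bis-Boc piperazinone A4.
- Merits: a C–C bond closes the ring at low temperature, the phenol emerges free, and the diaryl ether is made earlier without strain.
- Weak points: the new C5 centre is set through a 14-membered transition state with only the remote C2 centre to direct it, and it stays epimerisable next to the lactam carbonyl under the basic conditions. An N-Boc lactam under excess strong base risks carbamate migration or ring opening. The electrophile can oligomerise at any practical dilution.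
- Comparison: the elementary reactivity (1,6-addition to quinone methides) is better precedented than the cycloaddition chosen here, and the conditions are milder. The chosen plan sets against this that both stereocentres are bought rather than made, so its only selectivity question is regiochemical, and that it needs no preformed diaryl ether.

**Alternative 3:** The cut is the CH2–ring B bond. In the forward step a silane-mediated radical chain converts the iodomethyl group of sulfonamide A7 into a primary radical. The radical attacks the sulfonyl-bearing carbon of ring B through a five-membered transition state, the sulfonyl bridge is extruded, and the 13-membered sulfonamide ring becomes the 14-membered macrocycle A6.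
- Merits: an easier 13-membered ring is closed first and then expanded, both stereocentres are fixed beforehand, the two nitrogens come out differentiated, and the conditions are neutral and moderate in temperature.
- Weak points: a nucleophilic alkyl radical attacking an electron-rich, para-aryloxy arene is polarity-mismatched, and reduction of the radical by the silane and β-scission next to nitrogen compete. A7 needs a diaryl ether synthesis plus a macrocyclic sulfonamide closure, so two ring-forming operations precede the key step.
- Comparison: both plans rest on an unproven key step. This one runs cooler and has no regiochemical ambiguity. The chosen plan sets against it a larger driving force (aromatisation with gas loss) and a shorter path to the precursor through two cross-couplings.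

Key step: step 11

Assumption: the two N-Fmoc-3-iodo-L-alanine esters 3 and 11 are treated as purchasable (each is otherwise one Appel iodination from the commercial Fmoc-L-serine ester), and 25 is used as its commercial sulfate.

## Route

Step 1
Reactants: 1 coumalic acid (2-oxo-2H-pyran-5-carboxylic acid)
Product: 2 5-bromo-2H-pyran-2-one
Conditions: NBS (1.1 equiv), LiOAc, MeCN–H2O, rt
Reagents that add atoms: N-bromosuccinimide, O=C1CCC(=O)N1Br
Why: Hunsdiecker-type bromodecarboxylation replaces the carboxyl group on C5 by bromine through ipso-bromination and loss of CO2; holding the brominating agent near one equivalent restrains a second bromination at C3.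

Step 2
Reactants: 2 5-bromo-2H-pyran-2-one; 3 N-Fmoc-3-iodo-L-alanine tert-butyl ester
Product: 5 tert-butyl (2S)-2-(Fmoc-amino)-3-(2-oxo-2H-pyran-5-yl)propanoate, via alkylzinc iodide 4 (not isolated)
Conditions: Zn, I2 (cat.), DMF, rt; then 2, Pd2(dba)3, SPhos, 40 °C
Reagents that add atoms: none
Why: Negishi coupling of a serine-derived β-zincioalanine with a heteroaryl (vinylic) bromide, a standard route to β-aryl alanines. Zinc insertion and coupling do not touch the α-carbon, so the L configuration of 3 is carried into 5 (the descriptor changes from R to S only through the priority rules), and the organozinc is too mild to open the pyrone.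

Step 3
Reactants: 5 tert-butyl (2S)-2-(Fmoc-amino)-3-(2-oxo-2H-pyran-5-yl)propanoate
Product: 6 (2S)-2-(Fmoc-amino)-3-(2-oxo-2H-pyran-5-yl)propanoic acid
Conditions: TFA, CH2Cl2, rt
Reagents that add atoms: none
Why: Acidolysis of the tert-butyl ester with loss of 2-methylpropene; the Fmoc carbamate and the 2-pyrone are stable to acid.

Step 4
Reactants: 7 5-chloro-2-methoxyphenol
Product: 8 4-chloro-2-[(E)-1,2-dichloroethenyloxy]-1-methoxybenzene
Conditions: trichloroethylene, K2CO3, DMF, 70 °C
Reagents that add atoms: trichloroethylene, ClC=C(Cl)Cl
Why: O-Dichlorovinylation of a phenol: the carbonate eliminates HCl from trichloroethylene to dichloroacetylene, to which the phenoxide adds in the anti sense to give the E ether. Aryl chloride and methyl ether are inert.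

Step 5
Reactants: 8 4-chloro-2-[(E)-1,2-dichloroethenyloxy]-1-methoxybenzene
Product: 10 [(5-chloro-2-methoxyphenoxy)ethynyl]triisopropylsilane, via lithium aryloxyacetylide 9 (not isolated)
Conditions: n-BuLi (2.1 equiv), THF, −78 °C; then i-Pr3SiOTf, −78 °C to rt
Reagents that add atoms: triisopropylsilyl trifluoromethanesulfonate, CC(C)[Si](OS(=O)(=O)C(F)(F)F)(C(C)C)C(C)C
Why: Dichlorovinyl ether route to ynol ethers: deprotonation and β-elimination give the chloroalkyne, chlorine–lithium exchange gives acetylide 9, and C-silylation caps it. The step is placed here because nothing in 8 is attacked by an alkyllithium: an aryl chloride, unlike a bromide or iodide, does not exchange at −78 °C, and limiting the base to two equivalents avoids metalation between chlorine and oxygen.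

Step 6
Reactants: 10 [(5-chloro-2-methoxyphenoxy)ethynyl]triisopropylsilane; 11 N-Fmoc-3-iodo-L-alanine methyl ester
Product: 13 methyl (2S)-2-(Fmoc-amino)-3-{4-methoxy-3-[(triisopropylsilyl)ethynyloxy]phenyl}propanoate, via alkylzinc iodide 12 (not isolated)
Conditions: Zn, I2 (cat.), DMF, rt; then 10, Pd2(dba)3, XPhos, 45 °C
Reagents that add atoms: none
Why: Negishi coupling of a primary alkylzinc iodide with an aryl chloride, a coupling known for palladium catalysts with bulky dialkylbiarylphosphines. The α-centre of 11 is not involved and arrives as the S centre of 13; the bulky silyl group shields the ynol ether and the medium is free of acid.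

Step 7
Reactants: 13 methyl (2S)-2-(Fmoc-amino)-3-{4-methoxy-3-[(triisopropylsilyl)ethynyloxy]phenyl}propanoate
Product: 14 methyl (2S)-2-amino-3-{4-methoxy-3-[(triisopropylsilyl)ethynyloxy]phenyl}propanoate
Conditions: piperidine, DMF, rt
Reagents that add atoms: none
Why: Base-induced E1cB cleavage of the Fmoc carbamate; ynol ethers are inert to amines, and no acid is used between step 5 and step 11.

Step 8
Reactants: 6 (2S)-2-(Fmoc-amino)-3-(2-oxo-2H-pyran-5-yl)propanoic acid; 14 methyl (2S)-2-amino-3-{4-methoxy-3-[(triisopropylsilyl)ethynyloxy]phenyl}propanoate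
Product: 15 Fmoc-dipeptide methyl ester: methyl (2S)-2-{[(2S)-2-(Fmoc-amino)-3-(2-oxo-2H-pyran-5-yl)propanoyl]amino}-3-{4-methoxy-3-[(triisopropylsilyl)ethynyloxy]phenyl}propanoate
Conditions: i-PrN=C=N-i-Pr, ethyl cyano(hydroxyimino)acetate, CH2Cl2–DMF, 0 °C to rt (6 pre-activated)
Reagents that add atoms: none
Why: Carbodiimide/oxime-mediated amide coupling; the urethane-protected acid resists oxazolone racemisation, and using ring A as the amine partner keeps a free carboxylic acid away from the ynol ether.

Step 9
Reactants: 15 Fmoc-dipeptide methyl ester
Product: 17 (3S,6S)-3-{4-methoxy-3-[(triisopropylsilyl)ethynyloxy]benzyl}-6-[(2-oxo-2H-pyran-5-yl)methyl]piperazine-2,5-dione, via dipeptide amine 16 (not isolated)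
Conditions: Et2NH, MeCN, rt; evaporate; then toluene–2-butanol, 80 °C, 0.02 M
Reagents that add atoms: none
Why: Fmoc cleavage followed by 6-exo-trig aminolysis of the methyl ester (diketopiperazine formation), which is favourable for an L,L-dipeptide methyl ester. The volatile, hindered amine is removed before heating to spare the pyrone, and both centres are retained to give the cis diketopiperazine.

Step 10
Reactants: 17 silyl-capped diketopiperazine
Product: 18 (3S,6S)-3-[3-(ethynyloxy)-4-methoxybenzyl]-6-[(2-oxo-2H-pyran-5-yl)methyl]piperazine-2,5-dione
Conditions: Bu4NF (1.05 equiv), THF, 0 °C, short; used at once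
Reagents that add atoms: none
Why: Fluoride-induced protodesilylation of an alkynylsilane; it is done last and cold because the free ethynyl ether is the least stable compound of the route.

Step 11
Reactants: 18 ethynyl ether pyrone diketopiperazine
Product: 20 macrocyclic diaryl ether diketopiperazine, the (S,S)-cyclodipeptide whose ring B para oxygen is bonded to ring A ortho to its methoxy group, via bridged bicyclic lactone 19 (not isolated)
Conditions: 1,2-dichlorobenzene–N,N-dimethylacetamide (10:1), syringe-pump addition to 0.5 mM, 2,6-di-tert-butyl-4-methylpyridine, BHT, 160 °C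
Reagents that add atoms: none
Why: Proposed new method: the electron-rich ethynyl ether, nucleophilic at its terminal carbon, should add across C3 and C6 of the tethered 2-pyrone in an inverse-electron-demand intramolecular Diels–Alder reaction (terminal carbon to C6, oxygen-bearing carbon to C3) to give lactone 19, which loses CO2 by retro-[4+2] and leaves the aromatic ring B; the closest known reaction types are intramolecular 2-pyrone–alkyne cycloadditions with CO2 loss that give bent cyclophane arenes, and intermolecular inverse-demand additions of ynamines and ynol ethers to 2-pyrones. Ring B is closed by the [4+2]/retro-[4+2] pair (two new C–C bonds, six-membered, then aromatised), and the 14-membered ring is closed by the same two bonds as a macrocyclic cycloaddition in which the diketopiperazine and ring A form the tether. No new stereocentre remains: the two bridgehead centres of 19 vanish on aromatisation and the two diketopiperazine centres are untouched under neutral thermal conditions. The step needs para over meta bridging, which rests on matched polarisation (largest acceptor coefficient of the pyrone at C6, donor carbon of the ynol ether at its terminus), and intra- over intermolecular reaction, which rests on high dilution and on the cis side chains that fold over one face of the diketopiperazine. Aromatisation and gas loss make the sequence irreversible and pay for the bending of ring B; the hindered base and dry medium guard the ynol ether against adventitious acid.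

Step 12
Reactants: 20 macrocyclic diaryl ether diketopiperazine
Product: 21 macrocyclic (2S,5S)-piperazine methyl ether (both lactam carbonyls of 20 reduced to CH2)
Conditions: BH3·THF, THF, reflux; then MeOH, aq HCl, 60 °C; NaOH
Reagents that add atoms: none
Why: Borane reduction of both secondary lactams to amines, standard for 2,5-diketopiperazines; the diaryl ether, the methyl ether and the stereocentres are unaffected.

Step 13
Reactants: 21 macrocyclic piperazine methyl ether
Product: 22 macrocyclic (2S,5S)-piperazine phenol (the des-guanine core of 28)
Conditions: BBr3, CH2Cl2, −78 °C to rt; then MeOH; aq NaHCO3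
Reagents that add atoms: none
Why: Lewis acid cleavage of the aryl methyl ether by bromide attack on the boron-activated methyl group; diaryl ethers are not cleaved, and the amines are held as adducts until work-up.

Step 14
Reactants: 22 macrocyclic piperazine phenol
Product: 23 N,N'-bis-Boc macrocyclic piperazine phenol
Conditions: Boc2O, Et3N, MeOH, rt
Reagents that add atoms: di-tert-butyl dicarbonate, CC(C)(C)OC(=O)OC(=O)OC(C)(C)C
Why: Carbamate formation at both secondary amines; without an acylation catalyst the phenol is not acylated, and any aryl carbonate is methanolysed in the basic medium.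

Step 15
Reactants: 23 N,N'-bis-Boc macrocyclic piperazine phenol
Product: 24 N,N'-bis-Boc macrocyclic salicylaldehyde (formyl group on ring A ortho to the phenol, on the side away from the aryloxy group)
Conditions: MgCl2, Et3N, (CH2O)n, MeCN, reflux
Reagents that add atoms: paraformaldehyde (as formaldehyde), C=O
Why: MgCl2-mediated ortho-formylation of a phenol: the magnesium phenoxide delivers formaldehyde to the ortho carbon and a second formaldehyde accepts hydride. Para is blocked and the other ortho site carries the aryloxy group, so only the required position is open.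

Step 16
Reactants: 24 N,N'-bis-Boc macrocyclic salicylaldehyde; 25 2,5,6-triaminopyrimidin-4(3H)-one
Product: 27 N,N'-bis-Boc guanipiperazine A, via Schiff base 26 (not isolated)
Conditions: 25 (as sulfate), NaOAc, DMSO, 60 °C; then FeCl3 (cat.), air, 90 °C
Reagents that add atoms: none
Why: Imine formation at the most nucleophilic 5-amino group, addition of the 6-amino group to the imine carbon and aerobic dehydrogenation close the imidazole ring of the purine (oxidative variant of the Traube synthesis), a standard route to 8-arylguanines. The neutral medium keeps the carbamates.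

Step 17
Reactants: 27 N,N'-bis-Boc guanipiperazine A
Product: 28 guanipiperazine A
Conditions: TFA, i-Pr3SiH, CH2Cl2, rt; then NH3/MeOH
Reagents that add atoms: none
Why: Acidolysis of both tert-butyl carbamates; the piperazine centres are not epimerisable and the guanine and the diaryl ether are stable to acid.

## Compound list

1 | coumalic acid | O=C(O)c1ccc(=O)oc1 | starting material
2 | 5-bromo-2H-pyran-2-one | O=c1ccc(Br)co1 | intermediate
3 | N-Fmoc-3-iodo-L-alanine tert-butyl ester, tert-butyl (2R)-2-(Fmoc-amino)-3-iodopropanoate | CC(C)(C)OC(=O)[C@H](CI)NC(=O)OCC1c2ccccc2-c2ccccc12 | starting material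
4 | [(2R)-2-(Fmoc-amino)-3-tert-butoxy-3-oxopropyl]zinc iodide | CC(C)(C)OC(=O)[C@H](C[Zn]I)NC(=O)OCC1c2ccccc2-c2ccccc12 | intermediate
5 | tert-butyl (2S)-2-(Fmoc-amino)-3-(2-oxo-2H-pyran-5-yl)propanoate | CC(C)(C)OC(=O)[C@H](Cc1ccc(=O)oc1)NC(=O)OCC1c2ccccc2-c2ccccc12 | intermediate
6 | (2S)-2-(Fmoc-amino)-3-(2-oxo-2H-pyran-5-yl)propanoic acid | O=C(O)[C@H](Cc1ccc(=O)oc1)NC(=O)OCC1c2ccccc2-c2ccccc12 | intermediate
7 | 5-chloro-2-methoxyphenol | COc1ccc(Cl)cc1O | starting material
8 | 4-chloro-2-[(E)-1,2-dichloroethenyloxy]-1-methoxybenzene | Cl/C=C(/Cl)Oc1cc(Cl)ccc1OC | intermediate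
9 | lithium (5-chloro-2-methoxyphenoxy)acetylide | COc1ccc(Cl)cc1OC#C[Li] | intermediate
10 | [(5-chloro-2-methoxyphenoxy)ethynyl]triisopropylsilane | COc1ccc(Cl)cc1OC#C[Si](C(C)C)(C(C)C)C(C)C | intermediate
11 | N-Fmoc-3-iodo-L-alanine methyl ester, methyl (2R)-2-(Fmoc-amino)-3-iodopropanoate | COC(=O)[C@H](CI)NC(=O)OCC1c2ccccc2-c2ccccc12 | starting material
12 | [(2R)-2-(Fmoc-amino)-3-methoxy-3-oxopropyl]zinc iodide | COC(=O)[C@H](C[Zn]I)NC(=O)OCC1c2ccccc2-c2ccccc12 | intermediate
13 | methyl (2S)-2-(Fmoc-amino)-3-{4-methoxy-3-[(triisopropylsilyl)ethynyloxy]phenyl}propanoate | COC(=O)[C@H](Cc1ccc(OC)c(OC#C[Si](C(C)C)(C(C)C)C(C)C)c1)NC(=O)OCC1c2ccccc2-c2ccccc12 | intermediate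
14 | methyl (2S)-2-amino-3-{4-methoxy-3-[(triisopropylsilyl)ethynyloxy]phenyl}propanoate | COC(=O)[C@@H](N)Cc1ccc(OC)c(OC#C[Si](C(C)C)(C(C)C)C(C)C)c1 | intermediate
15 | Fmoc-L-(2-oxo-2H-pyran-5-yl)alanyl-L-{4-methoxy-3-[(triisopropylsilyl)ethynyloxy]phenyl}alanine methyl ester | COC(=O)[C@H](Cc1ccc(OC)c(OC#C[Si](C(C)C)(C(C)C)C(C)C)c1)NC(=O)[C@H](Cc1ccc(=O)oc1)NC(=O)OCC1c2ccccc2-c2ccccc12 | intermediate
16 | L-(2-oxo-2H-pyran-5-yl)alanyl-L-{4-methoxy-3-[(triisopropylsilyl)ethynyloxy]phenyl}alanine methyl ester (free amine) | COC(=O)[C@H](Cc1ccc(OC)c(OC#C[Si](C(C)C)(C(C)C)C(C)C)c1)NC(=O)[C@@H](N)Cc1ccc(=O)oc1 | intermediate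
17 | (3S,6S)-3-{4-methoxy-3-[(triisopropylsilyl)ethynyloxy]benzyl}-6-[(2-oxo-2H-pyran-5-yl)methyl]piperazine-2,5-dione | CC(C)[Si](C#COc1cc(C[C@@H]2NC(=O)[C@H](Cc3ccc(=O)oc3)NC2=O)ccc1OC)(C(C)C)C(C)C | intermediate
18 | (3S,6S)-3-[3-(ethynyloxy)-4-methoxybenzyl]-6-[(2-oxo-2H-pyran-5-yl)methyl]piperazine-2,5-dione | C#COc1cc(C[C@@H]2NC(=O)[C@H](Cc3ccc(=O)oc3)NC2=O)ccc1OC | intermediate
19 | bridged 2-oxabicyclo[2.2.2]octa-5,7-dien-3-one lactone inside the 14-membered ring (bridgehead configuration not specified; either face gives 20) | c1cc2cc(c1OC)OC3=CC4OC(=O)C3C=C4C[C@H]1C(=O)N[C@H](C(=O)N1)C2 | intermediate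
20 | macrocyclic diaryl ether (S,S)-diketopiperazine, ring A methyl ether | c1cc2cc(c1OC)Oc1ccc(cc1)C[C@H]1C(=O)N[C@H](C(=O)N1)C2 | intermediate
21 | macrocyclic diaryl ether (2S,5S)-piperazine, ring A methyl ether | c1cc2cc(c1OC)Oc1ccc(cc1)C[C@H]1CN[C@H](CN1)C2 | intermediate
22 | macrocyclic diaryl ether (2S,5S)-piperazine, ring A phenol | c1cc2cc(c1O)Oc1ccc(cc1)C[C@H]1CN[C@H](CN1)C2 | intermediate
23 | N,N'-bis-Boc macrocyclic piperazine phenol | c1cc2cc(c1O)Oc1ccc(cc1)C[C@H]1CN(C(=O)OC(C)(C)C)[C@H](CN1C(=O)OC(C)(C)C)C2 | intermediate
24 | N,N'-bis-Boc macrocyclic salicylaldehyde | O=Cc1cc2cc(c1O)Oc1ccc(cc1)C[C@H]1CN(C(=O)OC(C)(C)C)[C@H](CN1C(=O)OC(C)(C)C)C2 | intermediate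
25 | 2,5,6-triaminopyrimidin-4(3H)-one | Nc1nc(N)c(N)c(=O)[nH]1 | starting material
26 | 5-(arylmethylideneamino) Schiff base of 25 with 24 | Nc1nc(N)c(/N=C/c2cc3cc(c2O)Oc2ccc(cc2)C[C@H]2CN(C(=O)OC(C)(C)C)[C@H](CN2C(=O)OC(C)(C)C)C3)c(=O)[nH]1 | intermediate
27 | N,N'-bis-Boc guanipiperazine A | Nc1nc2nc(-c3cc4cc(c3O)Oc3ccc(cc3)C[C@H]3CN(C(=O)OC(C)(C)C)[C@H](CN3C(=O)OC(C)(C)C)C4)[nH]c2c(=O)[nH]1 | intermediate
28 | guanipiperazine A | Nc1nc2nc(-c3cc4cc(c3O)Oc3ccc(cc3)C[C@H]3CN[C@H](CN3)C4)[nH]c2c(=O)[nH]1 | target

## Step count and least certain steps

Total: 17 steps. Longest linear sequence: 14 steps (7 → 28, steps 4–17); the pyrone branch (steps 1–3) joins at step 8. Both stereocentres enter with 3 and 11 and are never made or inverted on the route.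

**Step 11 (key step).** The ethynyl ether may be consumed by oligomerisation or adventitious hydration at the temperature the unactivated pyrone needs, or bonding may occur in the meta sense and give the 13-membered isomer. The fallback closes the ring by a C–O bond with known chemistry, sets out from 11 and comes back at 22.
- The zinc reagent 12 made from 11 is coupled (Pd2(dba)3, SPhos) with commercial 5-iodo-2-methoxyphenol to give methyl N-Fmoc-3-hydroxy-4-methoxy-L-phenylalaninate F1.
- Piperidine frees methyl 3-hydroxy-4-methoxy-L-phenylalaninate F2.
- Carbodiimide coupling with commercial N-Boc-4-iodo-L-phenylalanine gives the dipeptide ester F3.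
- Acidolysis and warming close (3S,6S)-3-(3-hydroxy-4-methoxybenzyl)-6-(4-iodobenzyl)piperazine-2,5-dione F4.
- BH3·THF gives the corresponding (2S,5S)-piperazine F5, and Boc2O its N,N'-bis-Boc derivative F6.
- Intramolecular Ullmann etherification (CuI, N,N-dimethylglycine, Cs2CO3, dioxane, high dilution) closes the N,N'-bis-Boc macrocyclic piperazine methyl ether F7.
- BBr3 removes both carbamates and the methyl ether and delivers 22.

**Step 6.** Oxidative addition into the electron-rich C–Cl bond may be too slow to compete with protonation or β-elimination of the alkylzinc. Fallback: nickel-catalysed reductive cross-electrophile coupling of 10 with 11 (NiI2, 4,4'-di-tert-butyl-2,2'-bipyridine, Zn, NaI, N,N-dimethylacetamide). It joins the two halides directly through an alkyl radical and an arylnickel species, without a preformed organozinc, sets out from 10 and 11 and comes back at 13 with no new compound.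

**Step 10.** Fluoride may epimerise the diketopiperazine or open the pyrone, or the freed ethynyl ether may hydrate during isolation. The fallback keeps fluoride away from both groups, sets out from 14 and comes back at 18.
- Desilylation at the amino ester stage gives methyl (2S)-2-amino-3-[3-(ethynyloxy)-4-methoxyphenyl]propanoate F8.
- Acid 6, pre-activated so that no free acid meets the alkyne, is coupled to give the Fmoc-dipeptide with free ethynyl ether F9.
- Et2NH followed by warming passes through the dipeptide amine F10 and closes 18.

**Step 2.** The zinc reagent may decompose (protonation, β-elimination) faster than it couples with the bromopyrone, or the pyrone may be degraded at the metal. The fallback sets out from 1 and comes back at 5.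
- BH3·THF reduces the acid to 5-(hydroxymethyl)-2H-pyran-2-one F11.
- Appel bromination gives 5-(bromomethyl)-2H-pyran-2-one F12.
- Asymmetric phase-transfer alkylation of commercial glycine tert-butyl ester benzophenone imine (O-allyl-N-(9-anthracenylmethyl)cinchonidinium bromide, CsOH·H2O, CH2Cl2, −78 °C) gives tert-butyl (2S)-2-[(diphenylmethylidene)amino]-3-(2-oxo-2H-pyran-5-yl)propanoate F13.
- Aqueous citric acid releases tert-butyl (2S)-2-amino-3-(2-oxo-2H-pyran-5-yl)propanoate F14.
- Fmoc-OSu with NaHCO3 gives 5.

**Step 16.** The aerobic ring closure may stall at the Schiff base, or the electron-rich phenol may be oxidised instead. The fallback replaces oxidation by dehydration, sets out from 24 and comes back at 27.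
- Pinnick oxidation (NaClO2, NaH2PO4, 2-methyl-2-butene) gives the N,N'-bis-Boc macrocyclic salicylic acid F15.
- Carbodiimide coupling with the 5-amino group of 25 gives the 5-aroylamino-pyrimidinone F16.
- Cyclodehydration (hexamethyldisilazane, (NH4)2SO4, reflux) closes the imidazole ring to 27.

## Further compounds

F1 | step 11 | methyl N-Fmoc-3-hydroxy-4-methoxy-L-phenylalaninate | COC(=O)[C@H](Cc1ccc(OC)c(O)c1)NC(=O)OCC1c2ccccc2-c2ccccc12
F2 | step 11 | methyl 3-hydroxy-4-methoxy-L-phenylalaninate | COC(=O)[C@@H](N)Cc1ccc(OC)c(O)c1
F3 | step 11 | N-Boc-4-iodo-L-phenylalanyl-3-hydroxy-4-methoxy-L-phenylalanine methyl ester | COC(=O)[C@H](Cc1ccc(OC)c(O)c1)NC(=O)[C@H](Cc1ccc(I)cc1)NC(=O)OC(C)(C)C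
F4 | step 11 | (3S,6S)-3-(3-hydroxy-4-methoxybenzyl)-6-(4-iodobenzyl)piperazine-2,5-dione | COc1ccc(C[C@@H]2NC(=O)[C@H](Cc3ccc(I)cc3)NC2=O)cc1O
F5 | step 11 | (2S,5S)-2-(3-hydroxy-4-methoxybenzyl)-5-(4-iodobenzyl)piperazine | COc1ccc(C[C@@H]2NC[C@H](Cc3ccc(I)cc3)NC2)cc1O
F6 | step 11 | di-tert-butyl (2S,5S)-2-(3-hydroxy-4-methoxybenzyl)-5-(4-iodobenzyl)piperazine-1,4-dicarboxylate | COc1ccc(C[C@@H]2N(C(=O)OC(C)(C)C)C[C@H](Cc3ccc(I)cc3)N(C(=O)OC(C)(C)C)C2)cc1O
F7 | step 11 | N,N'-bis-Boc macrocyclic piperazine methyl ether | c1cc2cc(c1OC)Oc1ccc(cc1)C[C@H]1CN(C(=O)OC(C)(C)C)[C@H](CN1C(=O)OC(C)(C)C)C2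
F0 | step 6 | none | none
F8 | step 10 | methyl (2S)-2-amino-3-[3-(ethynyloxy)-4-methoxyphenyl]propanoate | COC(=O)[C@@H](N)Cc1ccc(OC)c(OC#C)c1
F9 | step 10 | Fmoc-L-(2-oxo-2H-pyran-5-yl)alanyl-L-[3-(ethynyloxy)-4-methoxyphenyl]alanine methyl ester | COC(=O)[C@H](Cc1ccc(OC)c(OC#C)c1)NC(=O)[C@H](Cc1ccc(=O)oc1)NC(=O)OCC1c2ccccc2-c2ccccc12
F10 | step 10 | L-(2-oxo-2H-pyran-5-yl)alanyl-L-[3-(ethynyloxy)-4-methoxyphenyl]alanine methyl ester (free amine) | COC(=O)[C@H](Cc1ccc(OC)c(OC#C)c1)NC(=O)[C@@H](N)Cc1ccc(=O)oc1
F11 | step 2 | 5-(hydroxymethyl)-2H-pyran-2-one | O=c1ccc(CO)co1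
F12 | step 2 | 5-(bromomethyl)-2H-pyran-2-one | O=c1ccc(CBr)co1
F13 | step 2 | tert-butyl (2S)-2-[(diphenylmethylidene)amino]-3-(2-oxo-2H-pyran-5-yl)propanoate | CC(C)(C)OC(=O)[C@H](Cc1ccc(=O)oc1)N=C(c1ccccc1)c1ccccc1
F14 | step 2 | tert-butyl (2S)-2-amino-3-(2-oxo-2H-pyran-5-yl)propanoate | CC(C)(C)OC(=O)[C@@H](N)Cc1ccc(=O)oc1
F15 | step 16 | N,N'-bis-Boc macrocyclic salicylic acid | O=C(O)c1cc2cc(c1O)Oc1ccc(cc1)C[C@H]1CN(C(=O)OC(C)(C)C)[C@H](CN1C(=O)OC(C)(C)C)C2
F16 | step 16 | 5-aroylamino derivative of 2,5,6-triaminopyrimidin-4(3H)-one | Nc1nc(N)c(NC(=O)c2cc3cc(c2O)Oc2ccc(cc2)C[C@H]2CN(C(=O)OC(C)(C)C)[C@H](CN2C(=O)OC(C)(C)C)C3)c(=O)[nH]1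
A1 | alternative 1 | N,N'-bis-Boc guanipiperazine A | Nc1nc2nc(-c3cc4cc(c3O)Oc3ccc(cc3)C[C@H]3CN(C(=O)OC(C)(C)C)[C@H](CN3C(=O)OC(C)(C)C)C4)[nH]c2c(=O)[nH]1
A2 | alternative 1 | N,N'-bis-Boc macrocyclic salicylaldehyde | O=Cc1cc2cc(c1O)Oc1ccc(cc1)C[C@H]1CN(C(=O)OC(C)(C)C)[C@H](CN1C(=O)OC(C)(C)C)C2
A3 | alternative 1 | 2,5,6-triaminopyrimidin-4(3H)-one | Nc1nc(N)c(N)c(=O)[nH]1
A4 | alternative 2 | macrocyclic bis-Boc piperazin-2-one with free ring A phenol | c1cc2cc(c1O)Oc1ccc(cc1)C[C@H]1CN(C(=O)OC(C)(C)C)[C@H](C(=O)N1C(=O)OC(C)(C)C)C2
A5 | alternative 2 | bis-Boc (S)-6-{4-[2-hydroxy-5-(phenylsulfonylmethyl)phenoxy]benzyl}piperazin-2-one | O=C1CN(C(=O)OC(C)(C)C)C[C@H](Cc2ccc(Oc3cc(CS(=O)(=O)c4ccccc4)ccc3O)cc2)N1C(=O)OC(C)(C)C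
A6 | alternative 3 | N4-Boc O-benzyl macrocyclic piperazine | c1cc2cc(c1OCc1ccccc1)Oc1ccc(cc1)C[C@H]1CN(C(=O)OC(C)(C)C)[C@H](CN1)C2
A7 | alternative 3 | 13-membered N1-arylsulfonyl N4-Boc 2-(iodomethyl)piperazine with ring A–O–ring B ether, O-benzyl | IC[C@H]1CN(C(=O)OC(C)(C)C)[C@@H]2CN1S(=O)(=O)c1ccc(cc1)Oc1cc(C2)ccc1OCc1ccccc1
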